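How much target did the flask hold at 40 h, and could any option raise it? The eta run is that flask followed so far; the delta run had less partner.

common to all: substrate 0.77 M; protic impurity 0.0385 M; temperature 60 °C
- eta: partner 1.39 M; the very flask that is asked about, followed so far
- delta: partner 0.69 M; run made earlier
- flask: partner 1.39 M; time 40 h

| run | time / h | target / % | substrate / % |
|---|---|---|---|
| eta | 2.50 | 15.0 | 41.4 |
| eta | 4.00 | 18.2 | 33.1 |
| eta | 6.00 | 18.0 | 27.5 |
| eta | 10.0 | 18.0 | 24.5 |
| eta | 15.0 | 16.9 | 23.2 |
| eta | 20.0 | 18.0 | 21.1 |
| eta | 30.0 | 15.7 | 18.9 |
| delta | 0.667 | 5.3 | 78.2 |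
| delta | 1.00 | 7.3 | 76.8 |
| delta | 1.33 | 7.4 | 71.6 |
| delta | 2.50 | 10.3 | 60.5 |
| delta | 3.00 | 9.5 | 57.7 |
| delta | 5.00 | 12.8 | 52.5 |
| delta | 8.00 | 12.1 | 47.4 |

(each reading ± 1 percentage point)

- target, in percent of the substrate first charged, at 40 h
- the option that brings most further target ("none" if no option brings more than 2 percentage points) (amber / green / teal / ochre / none)
- target present, with what was taken out counted in, in percent of the substrate first charged, after amber
- target present, with what was taken out counted in, in percent of the substrate first charged, after green

- amber: at 40 h add partner, 50.0% of the amount charged, then wait 3.0 d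
- green: change nothing and wait 3.0 d more
- teal: at 40 h take out 90% of the target then present, then wait 3.0 d
- ochre: at 40 h raise the temperature by 20 K, then wait 3.0 d

- removed target is counted in
- the earlier runs do not show what temperature does; that part of a forecast is a guess
- additions bring no volume worth counting

1. The puzzle: in eta the substrate fell by 12 percentage points between 4.00 h and 20.0 h, yet the target read 18.2% and then 18.0%.

2. I read the share, target per substrate consumed, at 2.50 h: eta gave 25.6% and delta 26.1%. So eta's fall should have brought 3.1 points of target, against a scatter of 1 point. I took it that target was being lost as it was made.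

3. From 4.00 h to 30.0 h, the share put eta's making at 3.6 points, and its target still read 2.5 points lower. This read 0.0139 h⁻¹: the leak, the fraction of the present target lost each hour, a first-order rate constant.

4. In eta, making over leaking read 6.13 between 2.50 h and 4.00 h, but 0.240 between 20.0 h and 30.0 h, below one. Counting no further making, I reckoned 13.7% at 40 h and 5.01% after green.

5. By the share, amber could turn the substrate read in eta at 30.0 h into 4.8 points of target, and even that on top of my green figure stays below my figure for 40 h. Teal banks target but needs new making. Ochre is a guess. I expected no gain above 2 points.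

The forecast, which said “substrate keeps creeping down while target stays flat”, gave 17.5%, 18.4% after amber, 17.8% after green and best none, its 40 h figure above mine.

The flask gave 12.6%, 6.48% after amber, 4.63% after green, and best none.

    substrate + partner → target (k = 0.170 M⁻¹ h⁻¹, Ea = 72.0 kJ mol⁻¹)
    substrate + partner → isomer of the product (k = 0.480 M⁻¹ h⁻¹, Ea = 78.0 kJ mol⁻¹)
    target → over-reaction product (k = 0.0140 h⁻¹, Ea = 121 kJ mol⁻¹)
    partner + protic impurity → quenched reagent (k = 4.40 M⁻¹ h⁻¹, Ea = 65.0 kJ mol⁻¹)
    2 partner → self-condensation product (k = 0.340 M⁻¹ h⁻¹, Ea = 69.0 kJ mol⁻¹)
    (constants at 60 °C)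

In the flask at 40.0 h, making over loss stood at 0.0327, below one. Reckoned with the leak, 12.6% came over 3.0 d to 4.63%, against 4.63% in the flask after green. A neighbouring flask held 0.35 M of partner, and at 40.0 h its partner, the limiting reagent, stood at 0% with substrate at 67.2%. The share on its consumed substrate gave 8.40%, and the leak, reckoned over 40 h, brought that to 4.82%; that neighbouring flask held 5.05% of target.

(The earlier runs and the new flask are simulated with constants of no real substance.)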